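# Proposed synthesis of 3-hydroxyglabrol by alkyne cyclotrimerisation

## The problem

3-Hydroxyglabrol (34) is a (2R,3R)-dihydroflavonol. Benzo ring A and pyranone ring C share the C4a–C8a bond of a chroman-4-one, and ring B is attached to C2 by a single bond.

Ring A is a 1,2,3,4-tetrasubstituted benzene. O1 (on C8a), a prenyl group (C8), a hydroxyl (C7) and the acyl carbon C4 (on C4a) sit on four adjacent carbons. The prenyl group lies between two oxygens, the position of a resorcinol that substitution chemistry reaches least cleanly.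

C2 and C3 are adjacent stereocentres, trans in the ring and anti in the open chain. C3 is α to the ketone and could be corrected from C2, but C2 cannot be corrected from C3. C2 is lost whenever the β-aryloxy ketone opens (base, or the quinone methide of the free 4'-phenol), and then both centres go. Both are therefore best set together in an acyclic precursor and not touched again.

Each prenyl group is ortho to a phenol. This excludes hydrogenolysis, osmium, peracids and strong electrophiles, and limits the acid strength of any final deprotection, since ortho-prenylphenols close to chromans.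

The feature that invites a cyclotrimerisation is that every ring A substituent is carried by a carbon that can start as an alkyne carbon:
- C8a(O1)≡C8(prenyl) as an ynol ether;
- C4a(acyl)≡C5 as an ynone;
- C7(O)≡C6 as an oxygenated acetylene.

Ring C (O1–C2–C3–C4) is then exactly the four-atom tether of a 1,7-diyne, and it holds both stereocentres away from the reacting carbons.

## Retrosynthesis

**Unmasking.** No skeletal bond is cut. Target 34 is traced to its bis(methoxymethyl) ether 33 (two acetal C–O bonds) and 33 to the silylated chromanone 31 (O7–Si and C5–Si). Fluoride comes first and acid last. While O3 and O4' are still protected, the 7-phenoxide formed by fluoride turns the ketone into a vinylogous carboxylate, so C3–H is not acidic and the quinone methide path at C2 is closed. The acid step then only has to spare the two prenyl groups.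

**Rings A and C.** In 31 the bonds C7–C8, C5–C6 and C4a–C8a are cut together, giving the acyclic diyne 30 and ethynyloxy(triisopropyl)silane 29. Cutting only O1–C8a or only C4–C4a would leave ring A to be built as a crowded arene by substitution chemistry. The triple cut removes both rings and turns each ring A substituent into a substituent of an sp carbon. The forward reaction must be a cross-cyclotrimerisation near room temperature, with the oxygen-bearing carbon of 29 ending next to C8. The trimethylsilyl group at C5 is kept as a removable steric marker for that purpose.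

**Ynone.** Diyne 30 is cut at C4–C4a: oxidation of propargylic alcohol 25, which comes from aldehyde 22 and ethynyltrimethylsilane 23. An amide or ester at C4 is not used, because no acyl group survives the butyllithium needed for the ynol ether. C4 is therefore carried as a silyl-protected primary alcohol (20 → 21 → 22), and the ynone is made last and used at once.

**Ynol ether.** In 20 the O1–C8a bond and the C8–CH2 bond are cut. The alkoxide of alcohol 14 adds to dichloroethyne made in the flask from trichloroethene 15, giving dichlorovinyl ether 17. Conversion to the lithium alkynyl ether and alkylation with prenyl bromide 2 follow. The C2–O bond itself is never broken, so the carbinol configuration of 14 is carried into 20. The forward steps need a substrate without carbonyl groups and a silyl group that does not migrate to the neighbouring alkoxide, hence the triisopropylsilyl ether on the primary oxygen.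

**Stereodiad.** Alcohol 14 comes from diol 13, and 13 from aldol adduct 12 by reductive removal of the auxiliary. Cutting C2–C3 of 12 gives glycolyl imide 10 and ring B aldehyde 4. An anti-selective glycolate aldol sets both stereocentres in one step and delivers the benzylic hydroxyl free and O3 already protected, which is the differentiation the ynol ether step needs. Dihydroxylation of a cinnamate is not an option because the prenyl alkene would react first.

**Building blocks.** Aldehyde 4 comes from 4-hydroxybenzaldehyde 1 and 2 by ortho C-prenylation (3) and acetal protection. Imide 10 comes from methyl glycolate 5 (via 6 and 7) and oxazolidinone 8. Siloxyalkyne 29 comes from acetylene 26 by oxidation of its lithium salt to the ynolate and O-silylation.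

## Roads not taken

**Alternative 1:** Danheiser benzannulation.
- Cut: C8–C8a, C6–C7 and C4a–C8a of ring A only.
- Forward step: irradiation of the diazo ketone A3 gives a vinylketene by Wolff rearrangement; it adds to the prenyl-bearing siloxyalkyne A2, and ring opening and 6π closure give the salicylate A1.
- Merits: this is a known reaction class for siloxyalkynes. Its regiochemistry places O1, prenyl and O7 exactly as needed. A2 is an ordinary substituted siloxyalkyne, easier to make than the parent compound 29.
- Weak points: only ring A is made. Ring C and both stereocentres remain, so the route returns to the ester-to-chalcone endgame, in which C2 is formed by phenol attack at an electron-rich benzylic carbon and can erode. A photochemical step is also needed.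
- Comparison: the ring-forming step is safer than step 16, and that is a real advantage. Against it the chosen plan sets that two rings are closed at once and that the stereocentres are fixed beforehand and are only spectators.

**Alternative 2:** Parham cyclisation.
- Cut: C4–C4a.
- Forward step: bromine–lithium exchange on the aryl ether A5 and attack of the aryllithium on the tethered Weinreb amide give the tris-silyl chromanone A4.
- Merits: the ring closure is known chemistry. Uniform silyl protection would allow a one-step fluoride deprotection with no acid, which is better than the endgame proposed here.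
- Weak points: A5 contains the O1–C2 bond between a 2,6-disubstituted phenol and a secondary para-oxygenated benzylic carbon of defined configuration. A Mitsunobu-type etherification there is hindered and prone to ionisation. Ring A must also first be made as a 1,2,3,4-tetrasubstituted bromoresorcinol.
- Comparison: the difficulty is moved from the ring closure to the precursor. The chosen plan avoids arene substitution chemistry altogether but has to set an unprecedented key step against a well-known one.

**Alternative 3:** Intramolecular SNAr.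
- Cut: O1–C8a.
- Forward step: the C2 alkoxide of the β-hydroxy ketone A7 displaces the ortho fluoride to give A6, with retention at C2.
- Merits: it uses the same anti-aldol diad and is clearly shorter than the chosen route, and every step is of a known type.
- Weak points: the nucleophile is the alkoxide of a β-hydroxy ketone, so retro-aldol cleavage competes. The fluoroarene is only weakly activated, because the ketone is para to an alkoxy donor and the fluorine is flanked by the prenyl group. The ring A piece needs directed metalation to place prenyl between fluorine and oxygen.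
- Comparison: this road is better in step count and in precedent. The chosen plan sets against it that no β-oxygenated ketone ever meets a strong base, that ring A needs no regiochemical substitution step, and that the cyclotrimerisation, if it works, is a general entry to 8-substituted 7-oxychromanones.

Key step: step 16

Remark: the 2,3-trans (2R,3R) configuration of 34 corresponds to an anti arrangement of O1 and O3 in every open-chain precursor. The CIP label of the O3-bearing carbon changes along the route only because its neighbours change rank.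

## Route

Step 1
Reactants: 1 4-hydroxybenzaldehyde; 2 1-bromo-3-methylbut-2-ene
Product: 3 4-hydroxy-3-(3-methylbut-2-enyl)benzaldehyde
Conditions: KOH (10% aq), rt
Reagents that add atoms: none
Why: Ambident phenoxide alkylation in water, where hydrogen bonding to oxygen favours C-alkylation at the free ortho position (para is blocked); the O-prenyl ether and bis-alkylated material are the expected, separable by-products.

Step 2
Reactants: 3 4-hydroxy-3-(3-methylbut-2-enyl)benzaldehyde
Product: 4 4-(methoxymethoxy)-3-(3-methylbut-2-enyl)benzaldehyde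
Conditions: MOMCl, i-Pr2NEt, CH2Cl2, 0 °C to rt
Reagents that add atoms: chloromethyl methyl ether, COCCl
Why: O-alkylation of the phenol to the methoxymethyl acetal, which is stable to hydride, alkoxide, butyllithium and fluoride and leaves with dilute acid.

Step 3
Reactants: 5 methyl glycolate
Product: 6 methyl 2-(methoxymethoxy)acetate
Conditions: MOMCl, i-Pr2NEt, CH2Cl2, 0 °C to rt
Reagents that add atoms: chloromethyl methyl ether, COCCl
Why: Acetal protection of the primary hydroxyl; this oxygen becomes O3 of the target.

Step 4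
Reactants: 6 methyl 2-(methoxymethoxy)acetate
Product: 7 2-(methoxymethoxy)acetic acid
Conditions: LiOH, THF/H2O, 0 °C; then cold dilute HCl to pH 3
Reagents that add atoms: lithium hydroxide, [Li+].[OH-]
Why: Ester saponification; brief cold acidification leaves the acetal intact.

Step 5
Reactants: 7 2-(methoxymethoxy)acetic acid; 8 (S)-4-benzyl-1,3-oxazolidin-2-one
Product: 10 (S)-4-benzyl-3-[2-(methoxymethoxy)acetyl]-1,3-oxazolidin-2-one, via mixed pivalic anhydride 9 (not isolated)
Conditions: PivCl, Et3N, THF, −20 °C; then 8, LiCl, rt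
Reagents that add atoms: none
Why: N-acylation of the oxazolidinone through the mixed anhydride (lithium chloride/amine protocol), which avoids making an acid chloride of the acetal-bearing acid.

Step 6
Reactants: 10 (S)-4-benzyl-3-[2-(methoxymethoxy)acetyl]-1,3-oxazolidin-2-one; 4 4-(methoxymethoxy)-3-(3-methylbut-2-enyl)benzaldehyde
Product: 12 (S)-4-benzyl-3-[(2R,3R)-3-hydroxy-2-(methoxymethoxy)-3-[4-(methoxymethoxy)-3-(3-methylbut-2-enyl)phenyl]propanoyl]-1,3-oxazolidin-2-one, via O-trimethylsilyl aldol adduct 11 (not isolated)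
Conditions: MgCl2 (20 mol %), Et3N, TMSCl, EtOAc, rt; then citric acid, MeOH
Reagents that add atoms: none
Why: Magnesium halide-catalysed anti-selective Evans aldol (soft enolisation, silyl trapping of the aldolate), for which non-enolisable aromatic aldehydes are the best acceptors. The chelated (Z)-enolate should be attacked on the face away from the benzyl group, as in auxiliary-controlled alkylations, which sets the O3-bearing carbon as R; the anti transition state then sets the carbinol carbon as R.

Step 7
Reactants: 12 (S)-4-benzyl-3-[(2R,3R)-3-hydroxy-2-(methoxymethoxy)-3-[4-(methoxymethoxy)-3-(3-methylbut-2-enyl)phenyl]propanoyl]-1,3-oxazolidin-2-one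
Product: 13 (1R,2S)-2-(methoxymethoxy)-1-[4-(methoxymethoxy)-3-(3-methylbut-2-enyl)phenyl]propane-1,3-diol
Conditions: LiBH4, MeOH (1 equiv), THF, 0 °C
Reagents that add atoms: none
Why: Reductive cleavage of the imide to the primary alcohol with release of the auxiliary; no stereocentre is touched and the prenyl alkene is inert to borohydride.

Step 8
Reactants: 13 (1R,2S)-2-(methoxymethoxy)-1-[4-(methoxymethoxy)-3-(3-methylbut-2-enyl)phenyl]propane-1,3-diol
Product: 14 (1R,2S)-2-(methoxymethoxy)-1-[4-(methoxymethoxy)-3-(3-methylbut-2-enyl)phenyl]-3-(triisopropylsilyloxy)propan-1-ol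
Conditions: TIPSCl, imidazole, DMF, 0 °C
Reagents that add atoms: chlorotriisopropylsilane, CC(C)[Si](Cl)(C(C)C)C(C)C
Why: Selective silylation of the primary over the hindered secondary benzylic hydroxyl; the bulky triisopropylsilyl group is chosen because it resists migration to the neighbouring alkoxide in the next step.

Step 9
Reactants: 14 (1R,2S)-2-(methoxymethoxy)-1-[4-(methoxymethoxy)-3-(3-methylbut-2-enyl)phenyl]-3-(triisopropylsilyloxy)propan-1-ol; 15 trichloroethene
Product: 17 triisopropyl{[(2S,3R)-3-{[(E)-1,2-dichloroethenyl]oxy}-2-(methoxymethoxy)-3-[4-(methoxymethoxy)-3-(3-methylbut-2-enyl)phenyl]propyl]oxy}silane, via dichloroethyne 16 (not isolated)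
Conditions: KH, THF, 0 °C; then 15, −40 °C to rt
Reagents that add atoms: none
Why: The standard trichloroethene route to alkynyl ethers: alkoxide-induced dehydrochlorination gives dichloroethyne, to which the alkoxide adds in trans fashion. The carbinol C–O bond is not broken, so C2 keeps its configuration, and the substrate has no group that a potassium alkoxide can attack.

Step 10
Reactants: 17 triisopropyl{[(2S,3R)-3-{[(E)-1,2-dichloroethenyl]oxy}-2-(methoxymethoxy)-3-[4-(methoxymethoxy)-3-(3-methylbut-2-enyl)phenyl]propyl]oxy}silane; 2 1-bromo-3-methylbut-2-ene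
Product: 20 triisopropyl{[(2S,3R)-2-(methoxymethoxy)-3-[4-(methoxymethoxy)-3-(3-methylbut-2-enyl)phenyl]-3-[(5-methylhex-4-en-1-yn-1-yl)oxy]propyl]oxy}silane, via chloroalkynyl ether 18 (not isolated), via lithium alkynyl ether 19 (not isolated)
Conditions: n-BuLi (2.1 equiv), THF, −78 to −40 °C; then 2, DMPU, −78 to 0 °C
Reagents that add atoms: none
Why: Dehydrochlorination and chlorine–lithium exchange give the lithium alkynyl ether, which is alkylated by the allylic bromide at its primary carbon (SN2). The product is kept cold and purified on base-washed silica, because secondary alkynyl ethers lose alkene by retro-ene reaction on warming and hydrate with acid.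

Step 11
Reactants: 20 triisopropyl{[(2S,3R)-2-(methoxymethoxy)-3-[4-(methoxymethoxy)-3-(3-methylbut-2-enyl)phenyl]-3-[(5-methylhex-4-en-1-yn-1-yl)oxy]propyl]oxy}silane
Product: 21 (2S,3R)-2-(methoxymethoxy)-3-[4-(methoxymethoxy)-3-(3-methylbut-2-enyl)phenyl]-3-[(5-methylhex-4-en-1-yn-1-yl)oxy]propan-1-ol
Conditions: Bu4NF, THF, 0 °C to rt
Reagents that add atoms: none
Why: Fluoride cleavage of the silyl ether; ynol ether, acetals and alkenes are inert to fluoride, and no other silyl group is present at this stage.

Step 12
Reactants: 21 (2S,3R)-2-(methoxymethoxy)-3-[4-(methoxymethoxy)-3-(3-methylbut-2-enyl)phenyl]-3-[(5-methylhex-4-en-1-yn-1-yl)oxy]propan-1-ol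
Product: 22 (2R,3R)-2-(methoxymethoxy)-3-[4-(methoxymethoxy)-3-(3-methylbut-2-enyl)phenyl]-3-[(5-methylhex-4-en-1-yn-1-yl)oxy]propanal
Conditions: IBX, DMSO/THF, rt; used crude
Reagents that add atoms: none
Why: Hypervalent iodine oxidation of a primary alcohol under neutral conditions. It is chosen because it frees neither a strong acid (the ynol ether would hydrate) nor an amine base (the β-alkynyloxy aldehyde can eliminate ynolate and can epimerise).

Step 13
Reactants: 22 (2R,3R)-2-(methoxymethoxy)-3-[4-(methoxymethoxy)-3-(3-methylbut-2-enyl)phenyl]-3-[(5-methylhex-4-en-1-yn-1-yl)oxy]propanal; 23 ethynyltrimethylsilane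
Product: 25 (4S,5R)-4-(methoxymethoxy)-5-[4-(methoxymethoxy)-3-(3-methylbut-2-enyl)phenyl]-5-[(5-methylhex-4-en-1-yn-1-yl)oxy]-1-(trimethylsilyl)pent-1-yn-3-ol (mixture of C3 epimers), via lithium (trimethylsilyl)acetylide 24 (not isolated)
Conditions: 23, n-BuLi, THF, −78 °C; then 22, −78 °C
Reagents that add atoms: none
Why: 1,2-Addition of a lithium acetylide to an aldehyde, fast at −78 °C relative to enolisation. The new carbinol centre is formed without control on purpose, since it is removed by oxidation in step 15.

Step 14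
Reactants: 26 acetylene
Product: 29 ethynyloxy(triisopropyl)silane, via lithium acetylide 27 (not isolated), via lithium ethynolate 28 (not isolated)
Conditions: n-BuLi, THF, −78 °C; t-BuOOLi (from t-BuOOH, LiN(SiMe3)2), −78 to 0 °C; then TIPSOTf, −78 to 0 °C
Reagents that add atoms: tert-butyl hydroperoxide, CC(C)(C)OO; triisopropylsilyl trifluoromethanesulfonate, CC(C)[Si](C(C)C)(C(C)C)OS(=O)(=O)C(F)(F)F
Why: Oxidation of a lithium acetylide by lithium tert-butyl peroxide to the ynolate and O-silylation with a bulky silyl triflate, the usual route to 1-siloxyalkynes, applied here to the parent acetylide. The hard, hindered triflate is chosen to favour oxygen over carbon silylation.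

Step 15
Reactants: 25 (4S,5R)-4-(methoxymethoxy)-5-[4-(methoxymethoxy)-3-(3-methylbut-2-enyl)phenyl]-5-[(5-methylhex-4-en-1-yn-1-yl)oxy]-1-(trimethylsilyl)pent-1-yn-3-ol
Product: 30 (4R,5R)-4-(methoxymethoxy)-5-[4-(methoxymethoxy)-3-(3-methylbut-2-enyl)phenyl]-5-[(5-methylhex-4-en-1-yn-1-yl)oxy]-1-(trimethylsilyl)pent-1-yn-3-one
Conditions: activated MnO2, CH2Cl2, rt; filtered and used at once
Reagents that add atoms: none
Why: Heterogeneous oxidation of a propargylic alcohol to the ynone under neutral conditions; both C3 epimers converge. No base is present that could expel the β-alkynyloxy group from the α-alkoxy ketone.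

Step 16
Reactants: 30 (4R,5R)-4-(methoxymethoxy)-5-[4-(methoxymethoxy)-3-(3-methylbut-2-enyl)phenyl]-5-[(5-methylhex-4-en-1-yn-1-yl)oxy]-1-(trimethylsilyl)pent-1-yn-3-one; 29 ethynyloxy(triisopropyl)silane
Product: 31 (2R,3R)-3-(methoxymethoxy)-2-[4-(methoxymethoxy)-3-(3-methylbut-2-enyl)phenyl]-8-(3-methylbut-2-enyl)-7-(triisopropylsilyloxy)-5-(trimethylsilyl)chroman-4-one
Conditions: [Rh(cod)2]BF4 (10 mol %), rac-BINAP (10 mol %), H2 (1 atm, 30 min) then Ar, CH2Cl2, rt; 29 (3 equiv), slow addition of 30
Reagents that add atoms: none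
Why: Proposed new method: a cationic monovalent rhodium–bisphosphine complex should bind the two tethered alkynes of 30 and couple them oxidatively, joining C4a to C8a and closing ring C as a six-membered ring fused to a rhodacyclopentadiene of trivalent rhodium; the donor ynol ether and acceptor ynone form a push–pull pair that should favour this coupling over reaction of 29 with itself. Insertion of 29 into the Rh–C5 bond and C–C reductive elimination then form C5–C6 and C7–C8 and close ring A as the arene, so both rings arise in one catalytic cycle as a formal [2+2+2] cycloaddition. The closest known reaction type is the cationic rhodium/BINAP cross-cyclotrimerisation of 1,7-diynes with monoalkynes, including alkynyl ethers; new here are a siloxyalkyne as the monoyne and the ynol ether/ynone pairing in the diyne. No stereocentre is formed; C2 and C3 lie on the tether, carry no bond to the metal and should pass unchanged. The step needs chemoselectivity for the cross reaction, which excess 29 and slow addition of 30 should secure. It also needs the oxygen-bearing carbon of 29 to bond to C8: the bulky trimethylsilyl group on C5 leaves room only for the CH end of 29, and the nucleophilic CH carbon of 29 matches the electrophilic β-carbon C5 of the ynone while its oxygen-bearing carbon matches the enol-ether carbon C8. Room temperature is essential because the secondary benzylic alkynyl ether fragments on heating.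

Step 17
Reactants: 31 (2R,3R)-3-(methoxymethoxy)-2-[4-(methoxymethoxy)-3-(3-methylbut-2-enyl)phenyl]-8-(3-methylbut-2-enyl)-7-(triisopropylsilyloxy)-5-(trimethylsilyl)chroman-4-one
Product: 33 (2R,3R)-7-hydroxy-3-(methoxymethoxy)-2-[4-(methoxymethoxy)-3-(3-methylbut-2-enyl)phenyl]-8-(3-methylbut-2-enyl)chroman-4-one, via 7-hydroxy-5-(trimethylsilyl)chromanone 32 (not isolated)
Conditions: Bu4NF (3 equiv), THF (wet), 0 to 40 °C
Reagents that add atoms: none
Why: Fluoride cleaves the aryl silyl ether at once and then the aryl–silicon bond, whose ipso carbon is ortho to the ketone (fluoride protodesilylation of ortho-acyl arylsilanes). The 7-phenoxide formed first makes the ketone a vinylogous carboxylate, which protects C3–H from deprotonation and ring opening, while O3 and O4' are still capped.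

Step 18
Reactants: 33 (2R,3R)-7-hydroxy-3-(methoxymethoxy)-2-[4-(methoxymethoxy)-3-(3-methylbut-2-enyl)phenyl]-8-(3-methylbut-2-enyl)chroman-4-one
Product: 34 3-hydroxyglabrol, (2R,3R)-3,7-dihydroxy-2-[4-hydroxy-3-(3-methylbut-2-enyl)phenyl]-8-(3-methylbut-2-enyl)chroman-4-one
Conditions: HCl (3 M), MeOH, 40 °C
Reagents that add atoms: none
Why: Acid-catalysed acetal exchange with methanol removes both methoxymethyl groups, as is common practice for prenylated flavonoids. Dilute acid and moderate temperature are chosen because ortho-prenylphenols cyclise to chromans in strong acid; the trans-dihydroflavonol is configurationally stable under these conditions.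

## Compound list

1 | 4-hydroxybenzaldehyde | O=Cc1ccc(O)cc1 | starting material
2 | 1-bromo-3-methylbut-2-ene | CC(C)=CCBr | starting material
3 | 4-hydroxy-3-(3-methylbut-2-enyl)benzaldehyde | CC(C)=CCc1cc(C=O)ccc1O | intermediate
4 | 4-(methoxymethoxy)-3-(3-methylbut-2-enyl)benzaldehyde | CC(C)=CCc1cc(C=O)ccc1OCOC | intermediate
5 | methyl glycolate | COC(=O)CO | starting material
6 | methyl 2-(methoxymethoxy)acetate | COCOCC(=O)OC | intermediate
7 | 2-(methoxymethoxy)acetic acid | COCOCC(=O)O | intermediate
8 | (S)-4-benzyl-1,3-oxazolidin-2-one | O=C1N[C@@H](Cc2ccccc2)CO1 | starting material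
9 | 2-(methoxymethoxy)acetic pivalic anhydride (not isolated) | COCOCC(=O)OC(=O)C(C)(C)C | intermediate
10 | (S)-4-benzyl-3-[2-(methoxymethoxy)acetyl]-1,3-oxazolidin-2-one | COCOCC(=O)N1[C@@H](Cc2ccccc2)COC1=O | intermediate
11 | (S)-4-benzyl-3-[(2R,3R)-2-(methoxymethoxy)-3-[4-(methoxymethoxy)-3-(3-methylbut-2-enyl)phenyl]-3-(trimethylsilyloxy)propanoyl]-1,3-oxazolidin-2-one (not isolated) | CC(C)=CCc1cc(ccc1OCOC)[C@@H](O[Si](C)(C)C)[C@@H](OCOC)C(=O)N1[C@@H](Cc2ccccc2)COC1=O | intermediate
12 | (S)-4-benzyl-3-[(2R,3R)-3-hydroxy-2-(methoxymethoxy)-3-[4-(methoxymethoxy)-3-(3-methylbut-2-enyl)phenyl]propanoyl]-1,3-oxazolidin-2-one | CC(C)=CCc1cc(ccc1OCOC)[C@@H](O)[C@@H](OCOC)C(=O)N1[C@@H](Cc2ccccc2)COC1=O | intermediate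
13 | (1R,2S)-2-(methoxymethoxy)-1-[4-(methoxymethoxy)-3-(3-methylbut-2-enyl)phenyl]propane-1,3-diol | CC(C)=CCc1cc(ccc1OCOC)[C@@H](O)[C@@H](OCOC)CO | intermediate
14 | (1R,2S)-2-(methoxymethoxy)-1-[4-(methoxymethoxy)-3-(3-methylbut-2-enyl)phenyl]-3-(triisopropylsilyloxy)propan-1-ol | CC(C)=CCc1cc(ccc1OCOC)[C@@H](O)[C@@H](OCOC)CO[Si](C(C)C)(C(C)C)C(C)C | intermediate
15 | trichloroethene | ClC=C(Cl)Cl | starting material
16 | dichloroethyne (not isolated) | ClC#CCl | intermediate
17 | triisopropyl{[(2S,3R)-3-{[(E)-1,2-dichloroethenyl]oxy}-2-(methoxymethoxy)-3-[4-(methoxymethoxy)-3-(3-methylbut-2-enyl)phenyl]propyl]oxy}silane | CC(C)=CCc1cc(ccc1OCOC)[C@@H](O/C(Cl)=C\Cl)[C@@H](OCOC)CO[Si](C(C)C)(C(C)C)C(C)C | intermediate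
18 | triisopropyl{[(2S,3R)-3-[(chloroethynyl)oxy]-2-(methoxymethoxy)-3-[4-(methoxymethoxy)-3-(3-methylbut-2-enyl)phenyl]propyl]oxy}silane (not isolated) | CC(C)=CCc1cc(ccc1OCOC)[C@@H](OC#CCl)[C@@H](OCOC)CO[Si](C(C)C)(C(C)C)C(C)C | intermediate
19 | {[(1R,2S)-2-(methoxymethoxy)-1-[4-(methoxymethoxy)-3-(3-methylbut-2-enyl)phenyl]-3-(triisopropylsilyloxy)propoxy]ethynyl}lithium (not isolated) | CC(C)=CCc1cc(ccc1OCOC)[C@@H](OC#C[Li])[C@@H](OCOC)CO[Si](C(C)C)(C(C)C)C(C)C | intermediate
20 | triisopropyl{[(2S,3R)-2-(methoxymethoxy)-3-[4-(methoxymethoxy)-3-(3-methylbut-2-enyl)phenyl]-3-[(5-methylhex-4-en-1-yn-1-yl)oxy]propyl]oxy}silane | CC(C)=CCc1cc(ccc1OCOC)[C@@H](OC#CCC=C(C)C)[C@@H](OCOC)CO[Si](C(C)C)(C(C)C)C(C)C | intermediate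
21 | (2S,3R)-2-(methoxymethoxy)-3-[4-(methoxymethoxy)-3-(3-methylbut-2-enyl)phenyl]-3-[(5-methylhex-4-en-1-yn-1-yl)oxy]propan-1-ol | CC(C)=CCc1cc(ccc1OCOC)[C@@H](OC#CCC=C(C)C)[C@@H](OCOC)CO | intermediate
22 | (2R,3R)-2-(methoxymethoxy)-3-[4-(methoxymethoxy)-3-(3-methylbut-2-enyl)phenyl]-3-[(5-methylhex-4-en-1-yn-1-yl)oxy]propanal | CC(C)=CCc1cc(ccc1OCOC)[C@@H](OC#CCC=C(C)C)[C@@H](OCOC)C=O | intermediate
23 | ethynyltrimethylsilane | C#C[Si](C)(C)C | starting material
24 | lithium (trimethylsilyl)acetylide (not isolated) | [Li]C#C[Si](C)(C)C | intermediate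
25 | (4S,5R)-4-(methoxymethoxy)-5-[4-(methoxymethoxy)-3-(3-methylbut-2-enyl)phenyl]-5-[(5-methylhex-4-en-1-yn-1-yl)oxy]-1-(trimethylsilyl)pent-1-yn-3-ol, both C3 epimers | CC(C)=CCc1cc(ccc1OCOC)[C@@H](OC#CCC=C(C)C)[C@@H](OCOC)C(O)C#C[Si](C)(C)C | intermediate
26 | acetylene | C#C | starting material
27 | lithium acetylide (not isolated) | [Li]C#C | intermediate
28 | lithium ethynolate (not isolated) | [Li]OC#C | intermediate
29 | ethynyloxy(triisopropyl)silane | C#CO[Si](C(C)C)(C(C)C)C(C)C | intermediate
30 | (4R,5R)-4-(methoxymethoxy)-5-[4-(methoxymethoxy)-3-(3-methylbut-2-enyl)phenyl]-5-[(5-methylhex-4-en-1-yn-1-yl)oxy]-1-(trimethylsilyl)pent-1-yn-3-one | CC(C)=CCc1cc(ccc1OCOC)[C@@H](OC#CCC=C(C)C)[C@@H](OCOC)C(=O)C#C[Si](C)(C)C | intermediate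
31 | (2R,3R)-3-(methoxymethoxy)-2-[4-(methoxymethoxy)-3-(3-methylbut-2-enyl)phenyl]-8-(3-methylbut-2-enyl)-7-(triisopropylsilyloxy)-5-(trimethylsilyl)chroman-4-one | CC(C)=CCc1cc([C@H]2Oc3c(c([Si](C)(C)C)cc(O[Si](C(C)C)(C(C)C)C(C)C)c3CC=C(C)C)C(=O)[C@@H]2OCOC)ccc1OCOC | intermediate
32 | (2R,3R)-7-hydroxy-3-(methoxymethoxy)-2-[4-(methoxymethoxy)-3-(3-methylbut-2-enyl)phenyl]-8-(3-methylbut-2-enyl)-5-(trimethylsilyl)chroman-4-one (not isolated) | CC(C)=CCc1cc([C@H]2Oc3c(c([Si](C)(C)C)cc(O)c3CC=C(C)C)C(=O)[C@@H]2OCOC)ccc1OCOC | intermediate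
33 | (2R,3R)-7-hydroxy-3-(methoxymethoxy)-2-[4-(methoxymethoxy)-3-(3-methylbut-2-enyl)phenyl]-8-(3-methylbut-2-enyl)chroman-4-one | CC(C)=CCc1cc([C@H]2Oc3c(ccc(O)c3CC=C(C)C)C(=O)[C@@H]2OCOC)ccc1OCOC | intermediate
34 | 3-hydroxyglabrol, (2R,3R)-3,7-dihydroxy-2-[4-hydroxy-3-(3-methylbut-2-enyl)phenyl]-8-(3-methylbut-2-enyl)chroman-4-one | CC(C)=CCc1cc([C@H]2Oc3c(ccc(O)c3CC=C(C)C)C(=O)[C@@H]2O)ccc1O | target

## Step count and least certain steps

Total: 18 steps. Longest linear sequence: 15 steps, from methyl glycolate 5 to 34 (steps 3–13 and 15–18).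

**Step 16 (key step, proposed new method).**
- What may go wrong: loss of the secondary benzylic alkynyl ether of 30 (retro-ene fragmentation, sigmatropic shift or ionisation of the C2–O bond at the Lewis-acidic cationic metal) before oxidative coupling, which is slowed by the silyl cap on the ynone. Also oligomerisation or isomerisation of 29 to a silylketene on the catalyst, and insertion of 29 in the wrong orientation.
- Fallback (known chemistry): sets out from aldehyde 4 and returns at 34. 2,4-Dihydroxyacetophenone is C-prenylated with 2 in aqueous KOH to 1-[2,4-dihydroxy-3-(3-methylbut-2-enyl)phenyl]ethanone F1. Both phenols are capped (NaH, MOMCl) to give 1-[2,4-bis(methoxymethoxy)-3-(3-methylbut-2-enyl)phenyl]ethanone F2. Claisen–Schmidt condensation of F2 with 4 (KOH, EtOH) gives (E)-1-[2,4-bis(methoxymethoxy)-3-(3-methylbut-2-enyl)phenyl]-3-[4-(methoxymethoxy)-3-(3-methylbut-2-enyl)phenyl]prop-2-en-1-one F3. Juliá–Colonna epoxidation (poly-L-leucine, urea–H2O2, DBU, THF) gives the trans-epoxy ketone [2,4-bis(methoxymethoxy)-3-(3-methylbut-2-enyl)phenyl][(2R,3S)-3-[4-(methoxymethoxy)-3-(3-methylbut-2-enyl)phenyl]oxiran-2-yl]methanone F4. Methanolic HCl then removes the three acetals and lets the freed 2'-phenol open the epoxide at the benzylic carbon, with the C3 oxygen retained and C2 settling trans to it, to give 34.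

**Step 14.**
- What may go wrong: silylation of the unhindered parent ynolate at carbon instead of oxygen (giving a silylketene), and disproportionation of monolithium acetylide on warming before it is oxidised.
- Fallback: sets out from trichloroethene 15 (and, for the cycloaddition, from 30) and returns at 34. Potassium tert-butoxide and 15 give 2-{[(E)-1,2-dichloroethenyl]oxy}-2-methylpropane F5 by the chemistry of step 9. n-BuLi followed by methanol gives tert-butoxyethyne F6, a terminal alkynyl ether that needs no ynolate. F6 replaces 29 in the cycloaddition with 30 to give (2R,3R)-7-tert-butoxy-3-(methoxymethoxy)-2-[4-(methoxymethoxy)-3-(3-methylbut-2-enyl)phenyl]-8-(3-methylbut-2-enyl)-5-(trimethylsilyl)chroman-4-one F7. Bu4NF removes the C5 silyl group to give (2R,3R)-7-tert-butoxy-3-(methoxymethoxy)-2-[4-(methoxymethoxy)-3-(3-methylbut-2-enyl)phenyl]-8-(3-methylbut-2-enyl)chroman-4-one F8. Methanolic HCl cleaves the aryl tert-butyl ether together with the two acetals to give 34. The price is a stronger acid treatment in the last step.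

**Step 6.**
- What may go wrong: poor simple diastereoselection. The α-alkoxy group of the glycolyl enolate can compete for magnesium and open a syn pathway, so the carbinol epimer of 12 may form alongside 12 while the auxiliary still fixes the O3-bearing carbon.
- Fallback: sets out from 14, then obtained as a mixture with its C1 epimer after steps 7 and 8, and returns at 14. The benzylic alcohol is oxidised (MnO2, CH2Cl2) to (S)-2-(methoxymethoxy)-1-[4-(methoxymethoxy)-3-(3-methylbut-2-enyl)phenyl]-3-(triisopropylsilyloxy)propan-1-one F9. F9 is reduced with Zn(BH4)2 (Et2O, −30 °C) under Cram-chelate control through the α-methoxymethoxy oxygen, which should deliver the anti alcohol 14. The carbinol centre is thus set by reduction and no longer by the aldol.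

**Step 17.**
- What may go wrong: slow cleavage of the C5–Si bond on the electron-rich 7-phenoxide ring, so that heating with basic fluoride is needed and ring opening of the β-aryloxy ketone (loss of C2) begins to compete.
- Fallback: sets out from aldehyde 22 and returns at 33. Ethynylmagnesium bromide adds to 22 to give (4S,5R)-4-(methoxymethoxy)-5-[4-(methoxymethoxy)-3-(3-methylbut-2-enyl)phenyl]-5-[(5-methylhex-4-en-1-yn-1-yl)oxy]pent-1-yn-3-ol F10 (both C3 epimers). MnO2 gives the terminal ynone (4R,5R)-4-(methoxymethoxy)-5-[4-(methoxymethoxy)-3-(3-methylbut-2-enyl)phenyl]-5-[(5-methylhex-4-en-1-yn-1-yl)oxy]pent-1-yn-3-one F11. Cycloaddition with 29 under the conditions of step 16 gives (2R,3R)-3-(methoxymethoxy)-2-[4-(methoxymethoxy)-3-(3-methylbut-2-enyl)phenyl]-8-(3-methylbut-2-enyl)-7-(triisopropylsilyloxy)chroman-4-one F12. Bu4NF at 0 °C then gives 33. The cost is that the orientation of 29 rests on electronic matching alone, without the steric marker.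

## Further compounds

F1 | step 16 | 1-[2,4-dihydroxy-3-(3-methylbut-2-enyl)phenyl]ethanone | CC(C)=CCc1c(O)ccc(C(C)=O)c1O
F2 | step 16 | 1-[2,4-bis(methoxymethoxy)-3-(3-methylbut-2-enyl)phenyl]ethanone | CC(C)=CCc1c(OCOC)ccc(C(C)=O)c1OCOC
F3 | step 16 | (E)-1-[2,4-bis(methoxymethoxy)-3-(3-methylbut-2-enyl)phenyl]-3-[4-(methoxymethoxy)-3-(3-methylbut-2-enyl)phenyl]prop-2-en-1-one | CC(C)=CCc1cc(/C=C/C(=O)c2ccc(OCOC)c(CC=C(C)C)c2OCOC)ccc1OCOC
F4 | step 16 | [2,4-bis(methoxymethoxy)-3-(3-methylbut-2-enyl)phenyl][(2R,3S)-3-[4-(methoxymethoxy)-3-(3-methylbut-2-enyl)phenyl]oxiran-2-yl]methanone | CC(C)=CCc1cc([C@@H]2O[C@H]2C(=O)c3ccc(OCOC)c(CC=C(C)C)c3OCOC)ccc1OCOC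
F5 | step 14 | 2-{[(E)-1,2-dichloroethenyl]oxy}-2-methylpropane | CC(C)(C)O/C(Cl)=C\Cl
F6 | step 14 | tert-butoxyethyne, 2-(ethynyloxy)-2-methylpropane | C#COC(C)(C)C
F7 | step 14 | (2R,3R)-7-tert-butoxy-3-(methoxymethoxy)-2-[4-(methoxymethoxy)-3-(3-methylbut-2-enyl)phenyl]-8-(3-methylbut-2-enyl)-5-(trimethylsilyl)chroman-4-one | CC(C)=CCc1cc([C@H]2Oc3c(c([Si](C)(C)C)cc(OC(C)(C)C)c3CC=C(C)C)C(=O)[C@@H]2OCOC)ccc1OCOC
F8 | step 14 | (2R,3R)-7-tert-butoxy-3-(methoxymethoxy)-2-[4-(methoxymethoxy)-3-(3-methylbut-2-enyl)phenyl]-8-(3-methylbut-2-enyl)chroman-4-one | CC(C)=CCc1cc([C@H]2Oc3c(ccc(OC(C)(C)C)c3CC=C(C)C)C(=O)[C@@H]2OCOC)ccc1OCOC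
F9 | step 6 | (S)-2-(methoxymethoxy)-1-[4-(methoxymethoxy)-3-(3-methylbut-2-enyl)phenyl]-3-(triisopropylsilyloxy)propan-1-one | CC(C)=CCc1cc(ccc1OCOC)C(=O)[C@@H](OCOC)CO[Si](C(C)C)(C(C)C)C(C)C
F10 | step 17 | (4S,5R)-4-(methoxymethoxy)-5-[4-(methoxymethoxy)-3-(3-methylbut-2-enyl)phenyl]-5-[(5-methylhex-4-en-1-yn-1-yl)oxy]pent-1-yn-3-ol, both C3 epimers | CC(C)=CCc1cc(ccc1OCOC)[C@@H](OC#CCC=C(C)C)[C@@H](OCOC)C(O)C#C
F11 | step 17 | (4R,5R)-4-(methoxymethoxy)-5-[4-(methoxymethoxy)-3-(3-methylbut-2-enyl)phenyl]-5-[(5-methylhex-4-en-1-yn-1-yl)oxy]pent-1-yn-3-one | CC(C)=CCc1cc(ccc1OCOC)[C@@H](OC#CCC=C(C)C)[C@@H](OCOC)C(=O)C#C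
F12 | step 17 | (2R,3R)-3-(methoxymethoxy)-2-[4-(methoxymethoxy)-3-(3-methylbut-2-enyl)phenyl]-8-(3-methylbut-2-enyl)-7-(triisopropylsilyloxy)chroman-4-one | CC(C)=CCc1cc([C@H]2Oc3c(ccc(O[Si](C(C)C)(C(C)C)C(C)C)c3CC=C(C)C)C(=O)[C@@H]2OCOC)ccc1OCOC
A1 | alternative 1 | methyl 2-hydroxy-3-(3-methylbut-2-enyl)-4-(triisopropylsilyloxy)benzoate | COC(=O)c1ccc(O[Si](C(C)C)(C(C)C)C(C)C)c(CC=C(C)C)c1O
A2 | alternative 1 | triisopropyl[(5-methylhex-4-en-1-yn-1-yl)oxy]silane | CC(C)=CCC#CO[Si](C(C)C)(C(C)C)C(C)C
A3 | alternative 1 | methyl (E)-5-diazo-4-oxopent-2-enoate | COC(=O)/C=C/C(=O)C=[N+]=[N-]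
A4 | alternative 2 | (2R,3R)-3,7-bis(tert-butyldimethylsilyloxy)-2-[4-(tert-butyldimethylsilyloxy)-3-(3-methylbut-2-enyl)phenyl]-8-(3-methylbut-2-enyl)chroman-4-one | CC(C)=CCc1cc([C@H]2Oc3c(ccc(O[Si](C)(C)C(C)(C)C)c3CC=C(C)C)C(=O)[C@@H]2O[Si](C)(C)C(C)(C)C)ccc1O[Si](C)(C)C(C)(C)C
A5 | alternative 2 | (2R,3R)-3-[6-bromo-3-(tert-butyldimethylsilyloxy)-2-(3-methylbut-2-enyl)phenoxy]-2-(tert-butyldimethylsilyloxy)-3-[4-(tert-butyldimethylsilyloxy)-3-(3-methylbut-2-enyl)phenyl]-N-methoxy-N-methylpropanamide | CC(C)=CCc1cc(ccc1O[Si](C)(C)C(C)(C)C)[C@@H](Oc1c(Br)ccc(O[Si](C)(C)C(C)(C)C)c1CC=C(C)C)[C@@H](O[Si](C)(C)C(C)(C)C)C(=O)N(C)OC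
A6 | alternative 3 | (2R,3R)-3,7-bis(methoxymethoxy)-2-[4-(methoxymethoxy)-3-(3-methylbut-2-enyl)phenyl]-8-(3-methylbut-2-enyl)chroman-4-one | CC(C)=CCc1cc([C@H]2Oc3c(ccc(OCOC)c3CC=C(C)C)C(=O)[C@@H]2OCOC)ccc1OCOC
A7 | alternative 3 | (2R,3R)-1-[2-fluoro-4-(methoxymethoxy)-3-(3-methylbut-2-enyl)phenyl]-3-hydroxy-2-(methoxymethoxy)-3-[4-(methoxymethoxy)-3-(3-methylbut-2-enyl)phenyl]propan-1-one | CC(C)=CCc1cc(ccc1OCOC)[C@@H](O)[C@@H](OCOC)C(=O)c1ccc(OCOC)c(CC=C(C)C)c1F
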